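**Note for the bench**

1. Late in the earlier runs, at 60.0 min, red has 63.8% of its L left and teal 86.1%, so I read loss constants of 0.00749 /min for red and 0.00249 /min for teal.

2. Their ratio, 3.01, stands close to the ratio of the D charges, 2.96. So I reckon the loss of L as first order in D.

3. Red's earlier reading gives 0.00712 /min at 25.0 min, against 0.00749 /min at 60.0 min. So at a given D, I treat L as falling pseudo-first-order.

4. What I carry is the halving time of L at the D charged, with D held at its charge: 2.28 h.

5. All four new flasks hold 16.2 mM of D, so my reckoning gives each the same halving time. When you come at 3.0 h, expect 40.2% of the L charged.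

6. Don't read lost L as J: at 60.0 min red shows 5.2% J against 36.2% of L lost. Leave the D charge alone: in my reckoning the halving time moves with it.

| flask | L | D | remark | time |
|---|---|---|---|---|
| red | 8 mM | 24 mM | run made earlier |  |
| teal | 8 mM | 8.1 mM | run made earlier |  |
| alder | 8.0 mM | 16.2 mM |  | 3.0 h |
| cedar | 12 mM | 16.2 mM |  | 3.0 h |
| birch | 20 mM | 16.2 mM |  | 3.0 h |
| elm | 25 mM | 16.2 mM |  | 3.0 h |

- red (time / min: J / %, L / %): 5.00: 1.3, 96.6; 12.0: 0, 92.7; 25.0: 0.8, 83.7; 60.0: 5.2, 63.8
- teal (time / min: J / %, L / %): 5.00: 0, 98.0; 12.0: 0.3, 98.0; 25.0: 0, 94.1; 60.0: 0.1, 86.1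

(scatter of a reading: 0.5 percentage points)

- the analysis behind the earlier runs scatters by 0.5 percentage points, standard deviation
- "hardly changes" means that all values lie within two and a half points (for a concentration: within two and a half percent of the largest)

- [J] at the end for alder, cedar, birch, elm, in this order
- how that number moves from the first to the last of them (falls, then rises / hardly changes / rises, then falls / falls all the way / rises all the way)

7. For J at the end in alder, cedar, birch and elm, the forecast says 1.23 mM, 1.38 mM, 1.42 mM, 1.37 mM, rises, then falls: “More L gives more J at first, then L competes for D and intermediates soak it up.”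

**Result**

Alder, cedar, birch and elm end with J at 0.951 mM, 1.00 mM, 0.860 mM, 0.723 mM, rises, then falls, so the shape agrees with the forecast, but the top stands at cedar, where the forecast has it at birch.

    L + D ⇌ Z + E (K = 0.700, k = 0.00480 /M/s)
    E + D ⇌ Z + Q (K = 2.00, k = 0.0300 /M/s)
    Q + D ⇌ Z + J (K = 36.0, k = 0.0110 /M/s)
    L + J → X (k = 0.0120 /M/s)
    Z + L → G (k = 0.00960 /M/s)

The row turns at 12 mM of L. Put to use again, 2.28 h gives 40.2% of the L charged left at 3.0 h, and alder ends at 37.6% of its L charged. Elm, with D down to 24.2% of its charge, ends at 41.3% of its L charged.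

The numbers in the tables are calculated with made-up constants; noise was put on by code.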